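**Strategy.** The six-membered carbocycle of helilupolone is disconnected into a four-carbon cyclobutenone unit (C1, C4, C5, C6) and a two-carbon alkyne unit (C2, C3). Heating 3-ethoxy-2,4,4-triprenylcyclobutenone with ethoxyacetylene triggers 4π ring opening, ketene–alkyne [2+2] addition, a second 4π opening and 6π closure, which inserts the alkyne carbons into the four-membered ring and delivers the fully substituted six-membered ring in one operation. The step exploits the alternating oxygens at ring carbons C1, C3 and C5 and the geminal prenyl pair at sp3 carbon C6, which blocks aromatisation, so the dienone level is reached directly. Hydrolysis of the two enol ethers and C-acylation at C2 complete the route.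

Key step: step 5

Remark: the target has no stereocentre (C6 carries two identical prenyl groups) and is a tautomeric β-triketone, so it is made as the achiral compound and drawn as the given dienol tautomer. Ring numbering throughout: C1 ring carbonyl, C2 acyl-bearing carbon, C3 and C5 oxygen-bearing carbons, C4 monoprenyl carbon, C6 diprenyl carbon; prenyl = 3-methylbut-2-en-1-yl.

**Step 1**
Reactants: 1 diethyl malonate; 2 prenyl bromide (1-bromo-3-methylbut-2-ene)
Product: 4 diethyl 2,2-bis(3-methylbut-2-en-1-yl)malonate, via monoprenyl malonate 3 (not isolated)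
Conditions: NaH (2.3 equiv), 2 (2.2 equiv), THF/DMF, 0 °C → rt
Reagents that add atoms: none
Why: Two successive SN2 C-alkylations of the malonate enolate with a reactive primary allylic bromide (malonic ester synthesis) should give the symmetrical dialkyl product, and no stereocentre is formed.

**Step 2**
Reactants: 4 diethyl 2,2-bis(3-methylbut-2-en-1-yl)malonate
Product: 6 5-methyl-2-(3-methylbut-2-en-1-yl)hex-4-enoic acid, via diprenylmalonic acid 5 (not isolated)
Conditions: KOH, EtOH/H2O, reflux; aq. HCl, 0 °C; then pyridine, 115 °C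
Reagents that add atoms: potassium hydroxide, [K+].[OH-]
Why: Saponification gives the geminal diacid, which should lose CO2 through the usual cyclic transition state (malonic acid decarboxylation), and the weakly basic pyridine keeps the acid from lactonising onto a prenyl double bond.

**Step 3**
Reactants: 7 ethoxyacetylene; 2 prenyl bromide
Product: 9 1-ethoxy-5-methylhex-4-en-1-yne, via lithium ethoxyacetylide 8 (not isolated)
Conditions: n-BuLi, THF, −78 °C; then 2, HMPA, −78 °C → rt
Reagents that add atoms: none
Why: Deprotonation of the terminal ynol ether and SN2 alkylation of the lithium acetylide at the primary carbon of the allylic bromide (acetylide alkylation) should give the internal ynol ether.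

**Step 4**
Reactants: 6 5-methyl-2-(3-methylbut-2-en-1-yl)hex-4-enoic acid; 9 1-ethoxy-5-methylhex-4-en-1-yne
Product: 12 3-ethoxy-2,4,4-tris(3-methylbut-2-en-1-yl)cyclobut-2-en-1-one, via acid chloride 10 (not isolated), via dialkylketene 11 (not isolated)
Conditions: (COCl)2, DMF (cat.), CH2Cl2, 0 °C → rt, evaporate; then 9 (1.5 equiv), Et3N, MeCN, rt → 50 °C
Reagents that add atoms: none
Why: Dehydrochlorination of the acid chloride gives the dialkylketene, which should undergo the regioselective ketene–ynol ether [2+2] cycloaddition (the nucleophilic prenyl-bearing alkyne carbon bonds to the ketene carbonyl carbon) to give the 3-ethoxycyclobutenone.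

**Step 5**
Reactants: 12 3-ethoxy-2,4,4-tris(3-methylbut-2-en-1-yl)cyclobut-2-en-1-one; 7 ethoxyacetylene
Product: 16 3,5-diethoxy-4,6,6-tris(3-methylbut-2-en-1-yl)cyclohexa-2,4-dien-1-one, via vinylketene 13 (not isolated), via 4-alkenylcyclobutenone 14 (not isolated), via dienylketene 15 (not isolated)
Conditions: 7 (5 equiv), toluene, sealed tube, Ar, 80 → 110 °C
Reagents that add atoms: none
Why: Thermal conrotatory 4π opening of the C(=O)–C(prenyl)2 bond of 12 gives vinylketene 13, which adds ethoxyacetylene in a [2+2] cycloaddition to cyclobutenone 14; a second 4π opening gives dienylketene 15, whose ketene carbon closes onto the C(prenyl)2 terminus, so that the four ring carbons of 12 and the two alkyne carbons form the six-membered ring of 16 (four-to-six ring expansion). The closest known reaction is the Danheiser benzannulation of cyclobutenones with alkoxyalkynes, together with the thermal closure of dienylketenes to 6,6-disubstituted cyclohexa-2,4-dienones. The six-membered ring closes by a thermal disrotatory 6π electrocyclisation that makes the C1–C6 bond, after C1–C2 and C3–C4 were made in the [2+2] step. No stereocentre is created, because C6 carries two identical prenyl groups, and a wrong C3=C4 geometry in 15 is corrected by reversible ring opening of 14. The step needs the 1,3,5-oxygen pattern, secured by the polarisation of the ynol ether (its CH carbon bonds to the ketene carbonyl carbon), and it needs capture of 13 to be faster than a [1,5]-hydrogen shift from the inward prenyl CH2, secured by the excess of the small, strongly nucleophilic alkyne. The quaternary C6 blocks tautomerisation to a phenol and the prenyl group at C4 blocks a Cope shift of a C6 prenyl group to the para position, so the dienone should survive the heating.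

**Step 6**
Reactants: 16 3,5-diethoxy-4,6,6-tris(3-methylbut-2-en-1-yl)cyclohexa-2,4-dien-1-one
Product: 18 3,5-dihydroxy-4,6,6-tris(3-methylbut-2-en-1-yl)cyclohexa-2,4-dien-1-one, via mono-ethyl ether 17 (not isolated)
Conditions: 2 M HCl, THF, 40 °C, Ar
Reagents that add atoms: water, O
Why: Acid-catalysed hydrolysis of the two vinylogous ester units (addition of water at C3 and C5, loss of ethanol) should give the enolised cyclohexane-1,3,5-trione, while dilute acid at 40 °C leaves the prenyl double bonds untouched.

**Step 7**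
Reactants: 18 3,5-dihydroxy-4,6,6-tris(3-methylbut-2-en-1-yl)cyclohexa-2,4-dien-1-one; 19 3-phenylpropanoic acid
Product: 21 helilupolone, via enol ester 20 (not isolated)
Conditions: DCC, DMAP (1.2 equiv), CH2Cl2, 0 °C → rt; 1 M HCl work-up
Reagents that add atoms: none
Why: Carbodiimide activation gives the enol ester and DMAP should transfer the acyl group from oxygen to C2 (Steglich-type O→C acyl migration, as used for 2-acylcyclohexane-1,3-diones), C2 being the only carbon at which the product is an enolisable, chelated β-triketone and therefore the thermodynamic sink.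

**Compound list**

1 | diethyl malonate | CCOC(=O)CC(=O)OCC | starting material
2 | prenyl bromide (1-bromo-3-methylbut-2-ene) | CC(C)=CCBr | starting material
3 | diethyl 2-(3-methylbut-2-en-1-yl)malonate | CCOC(=O)C(CC=C(C)C)C(=O)OCC | intermediate
4 | diethyl 2,2-bis(3-methylbut-2-en-1-yl)malonate | CCOC(=O)C(CC=C(C)C)(CC=C(C)C)C(=O)OCC | intermediate
5 | 2,2-bis(3-methylbut-2-en-1-yl)malonic acid | OC(=O)C(CC=C(C)C)(CC=C(C)C)C(=O)O | intermediate
6 | 5-methyl-2-(3-methylbut-2-en-1-yl)hex-4-enoic acid | CC(C)=CCC(CC=C(C)C)C(=O)O | intermediate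
7 | ethoxyacetylene (ethyl ethynyl ether) | C#COCC | starting material
8 | lithium ethoxyacetylide | [Li]C#COCC | intermediate
9 | 1-ethoxy-5-methylhex-4-en-1-yne | CCOC#CCC=C(C)C | intermediate
10 | 5-methyl-2-(3-methylbut-2-en-1-yl)hex-4-enoyl chloride | CC(C)=CCC(CC=C(C)C)C(=O)Cl | intermediate
11 | bis(3-methylbut-2-en-1-yl)ketene | CC(C)=CCC(CC=C(C)C)=C=O | intermediate
12 | 3-ethoxy-2,4,4-tris(3-methylbut-2-en-1-yl)cyclobut-2-en-1-one | CCOC1=C(CC=C(C)C)C(=O)C1(CC=C(C)C)CC=C(C)C | intermediate
13 | vinylketene, 3-ethoxy-7-methyl-2,4-bis(3-methylbut-2-en-1-yl)octa-1,3,6-trien-1-one | O=C=C(CC=C(C)C)C(OCC)=C(CC=C(C)C)CC=C(C)C | intermediate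
14 | 3-ethoxy-4-[1-ethoxy-5-methyl-2-(3-methylbut-2-en-1-yl)hexa-1,4-dien-1-yl]-4-(3-methylbut-2-en-1-yl)cyclobut-2-en-1-one | O=C1C=C(OCC)C1(CC=C(C)C)C(OCC)=C(CC=C(C)C)CC=C(C)C | intermediate
15 | dienylketene, (3E)-3,5-diethoxy-9-methyl-4,6-bis(3-methylbut-2-en-1-yl)deca-1,3,5,8-tetraen-1-one | O=C=C/C(OCC)=C(CC=C(C)C)\C(OCC)=C(CC=C(C)C)CC=C(C)C | intermediate
16 | 3,5-diethoxy-4,6,6-tris(3-methylbut-2-en-1-yl)cyclohexa-2,4-dien-1-one | O=C1C=C(OCC)C(CC=C(C)C)=C(OCC)C1(CC=C(C)C)CC=C(C)C | intermediate
17 | 5-ethoxy-3-hydroxy-4,6,6-tris(3-methylbut-2-en-1-yl)cyclohexa-2,4-dien-1-one (the mono-ether expected from attack at the less hindered C3) | O=C1C=C(O)C(CC=C(C)C)=C(OCC)C1(CC=C(C)C)CC=C(C)C | intermediate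
18 | 3,5-dihydroxy-4,6,6-tris(3-methylbut-2-en-1-yl)cyclohexa-2,4-dien-1-one (enolised 2,2,4-triprenylcyclohexane-1,3,5-trione) | CC(C)=CCC1=C(O)C(CC=C(C)C)(CC=C(C)C)C(=O)C=C1O | intermediate
19 | 3-phenylpropanoic acid | OC(=O)CCc1ccccc1 | starting material
20 | 5-hydroxy-4,4,6-tris(3-methylbut-2-en-1-yl)-3-oxocyclohexa-1,5-dien-1-yl 3-phenylpropanoate | CC(C)=CCC1=C(O)C(CC=C(C)C)(CC=C(C)C)C(=O)C=C1OC(=O)CCc2ccccc2 | intermediate
21 | helilupolone, 3,5-dihydroxy-4,6,6-tris(3-methylbut-2-en-1-yl)-2-(3-phenylpropanoyl)cyclohexa-2,4-dien-1-one | CC(C)=CCC1=C(O)C(CC=C(C)C)(CC=C(C)C)C(=O)C(C(=O)CCc2ccccc2)=C1O | target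

**Step count**

Total: 7 steps. Longest linear sequence: 6 steps (1, 2, 4, 5, 6, 7); step 3 is a one-step side branch.

**Steps most likely to fail**

**Step 5 (key step).** Capture of the tetrasubstituted vinylketene by the alkyne may be too slow. A [1,5]-hydrogen shift from the inward prenyl CH2 to the ketene carbon, or thermal loss of the volatile alkyne, would then take over. At the temperature needed for the second ring opening a prenyl group may also migrate from C6 via the carbonyl oxygen to C2, with aromatisation.

Fallback: the substituents are redistributed between the two partners, so that the ketene to be captured is monosubstituted at the ketene carbon and the alkyne is the less volatile internal ynol ether. The fallback sets out from acid 6 and comes back to the route at 18. Acid 6 is converted via 10 and 11 as in step 4, but with ethoxyacetylene 7 in place of 9, to give 3-ethoxy-4,4-bis(3-methylbut-2-en-1-yl)cyclobut-2-en-1-one F1. F1 is heated with ynol ether 9 (toluene, 80 °C) and should give, by the same ring-opening/[2+2]/ring-opening/6π sequence, 3,5-diethoxy-2,6,6-tris(3-methylbut-2-en-1-yl)cyclohexa-2,4-dien-1-one F2, the regioisomer with the prenyl group on the other side of the ring. Its free C4–H leaves a Cope channel open, so it is hydrolysed at once (2 M HCl, THF, 40 °C) to the enolised trione 18, at which the two regioisomers converge.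

**Step 4.** Dehydrochlorination of the hindered α,α-dialkyl acid chloride may be slow. The ynol ether would then be consumed by direct acylation or by addition of HCl from the ammonium salt before enough ketene is present, and the hindered ketene may add only sluggishly to the internal alkyne.

Fallback: the neutral ketene is replaced by the much more electrophilic keteniminium ion, generated without an acid chloride in the cycloaddition flask. The fallback sets out from acid 6 and comes back at 12. Acid 6 is converted via chloride 10 with dimethylamine into N,N,5-trimethyl-2-(3-methylbut-2-en-1-yl)hex-4-enamide F3. Tf2O and 2,4,6-collidine (CH2Cl2, −20 °C) should give N,N-dimethyl-2,2-bis(3-methylbut-2-en-1-yl)keteniminium triflate F4. Addition of ynol ether 9 should give, by keteniminium–alkyne [2+2] cycloaddition, N-[3-ethoxy-2,4,4-tris(3-methylbut-2-en-1-yl)cyclobut-2-en-1-ylidene]-N-methylmethanaminium triflate F5. Hydrolysis in aqueous acetate buffer (pH 4) should then release cyclobutenone 12.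

**Step 7.** The acylation may stop at oxygen, or the acyl group may be shuttled between the three enol oxygens and C4 without settling at C2. The electron-rich trione may also autoxidise before it is acylated.

Fallback: the acyl carbon is brought in with the alkyne of the ring expansion, so no C-acylation is needed. The fallback sets out from cyclobutenone 12 (with acetylide 8 made from 7 as in step 3) and comes back at 21. Acetylide 8 is added to commercial 3-phenylpropanal (O=CCCc1ccccc1; THF, −78 °C) to give lithium 1-ethoxy-5-phenylpent-1-yn-3-olate F6. This is silylated in the same flask (TBSCl, DMPU) to tert-butyl[(1-ethoxy-5-phenylpent-1-yn-3-yl)oxy]dimethylsilane F7. Heating F7 with 12 (toluene, 80 → 110 °C) should give, with the same regiochemistry as in step 5, racemic 2-{1-[(tert-butyldimethylsilyl)oxy]-3-phenylpropyl}-3,5-diethoxy-4,6,6-tris(3-methylbut-2-en-1-yl)cyclohexa-2,4-dien-1-one F8. TBAF (THF, 0 °C) should give 3,5-diethoxy-2-(1-hydroxy-3-phenylpropyl)-4,6,6-tris(3-methylbut-2-en-1-yl)cyclohexa-2,4-dien-1-one F9. Dess–Martin periodinane (NaHCO3, CH2Cl2) should give 3,5-diethoxy-4,6,6-tris(3-methylbut-2-en-1-yl)-2-(3-phenylpropanoyl)cyclohexa-2,4-dien-1-one F10, which removes the carbinol stereocentre. Hydrolysis of the two enol ethers (1 M HCl, THF, rt) should then give 21.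

**Further compounds**

F1 | step 5 | 3-ethoxy-4,4-bis(3-methylbut-2-en-1-yl)cyclobut-2-en-1-one | CCOC1=CC(=O)C1(CC=C(C)C)CC=C(C)C
F2 | step 5 | 3,5-diethoxy-2,6,6-tris(3-methylbut-2-en-1-yl)cyclohexa-2,4-dien-1-one | O=C1C(CC=C(C)C)=C(OCC)C=C(OCC)C1(CC=C(C)C)CC=C(C)C
F3 | step 4 | N,N,5-trimethyl-2-(3-methylbut-2-en-1-yl)hex-4-enamide | CC(C)=CCC(CC=C(C)C)C(=O)N(C)C
F4 | step 4 | N,N-dimethyl-2,2-bis(3-methylbut-2-en-1-yl)keteniminium triflate | CC(C)=CCC(CC=C(C)C)=C=[N+](C)C.[O-]S(=O)(=O)C(F)(F)F
F5 | step 4 | N-[3-ethoxy-2,4,4-tris(3-methylbut-2-en-1-yl)cyclobut-2-en-1-ylidene]-N-methylmethanaminium triflate | CCOC1=C(CC=C(C)C)C(=[N+](C)C)C1(CC=C(C)C)CC=C(C)C.[O-]S(=O)(=O)C(F)(F)F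
F6 | step 7 | lithium 1-ethoxy-5-phenylpent-1-yn-3-olate | [Li]OC(C#COCC)CCc1ccccc1
F7 | step 7 | tert-butyl[(1-ethoxy-5-phenylpent-1-yn-3-yl)oxy]dimethylsilane | CCOC#CC(O[Si](C)(C)C(C)(C)C)CCc1ccccc1
F8 | step 7 | 2-{1-[(tert-butyldimethylsilyl)oxy]-3-phenylpropyl}-3,5-diethoxy-4,6,6-tris(3-methylbut-2-en-1-yl)cyclohexa-2,4-dien-1-one | O=C1C(C(O[Si](C)(C)C(C)(C)C)CCc2ccccc2)=C(OCC)C(CC=C(C)C)=C(OCC)C1(CC=C(C)C)CC=C(C)C
F9 | step 7 | 3,5-diethoxy-2-(1-hydroxy-3-phenylpropyl)-4,6,6-tris(3-methylbut-2-en-1-yl)cyclohexa-2,4-dien-1-one | O=C1C(C(O)CCc2ccccc2)=C(OCC)C(CC=C(C)C)=C(OCC)C1(CC=C(C)C)CC=C(C)C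
F10 | step 7 | 3,5-diethoxy-4,6,6-tris(3-methylbut-2-en-1-yl)-2-(3-phenylpropanoyl)cyclohexa-2,4-dien-1-one | O=C1C(C(=O)CCc2ccccc2)=C(OCC)C(CC=C(C)C)=C(OCC)C1(CC=C(C)C)CC=C(C)C
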